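**Retrosynthetic overview**

- The target is numbered as a 6‑oxabicyclo[3.2.1]octan‑7‑one (carbocycle C1–C2–C3–C4–C5–C8; lactone bridge C1–C7(=O)–O6–C5). The butenolide comes from cross‑metathesis of a C1 allyl group with α‑methylene‑γ‑butyrolactone and an exo‑to‑endo double‑bond shift. The lactone and C5 come from isopropenyl addition to a C5 ketone, whose alkoxide is acylated by the syn‑axial C1 ester.
- Enabling feature: the γ‑keto ester pattern C5(=O)–C8–C1(CO2Me) inside the carbocycle, with C8 carrying the propanoate arm. This is the signature of a 1,2‑acyl shift, so the six‑membered ring is cut back to a cyclopentanone β‑keto ester (C5, C4, C3, C2, C1) whose quaternary C1 carries C8 as an iodo‑substituted arm.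
- Key event: radical one‑carbon ring expansion (C8 inserts between C5 and C1), continued in the same chain by allylation of the C1 radical anti to the C2 methyl and the C8 arm. This enlarges the ring, makes the C8–C5 and C1–allyl bonds, and sets C8 and the quaternary C1.
- Precursor from the chiral pool: (R)‑pulegone supplies C2 with its methyl group (Favorskii contraction, ozonolysis); acetylene supplies C8; methyl iodoacetate supplies the ester arm.
- Ring order: cyclopentanone (from pulegone) → cyclohexanone (key step) → bridged γ‑lactone → butenolide.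

Key step: step 5

Remark on the chemistry: (R)‑(+)‑pulegone is taken as the required enantiomer because its methyl‑bearing carbon has the configuration (R) of C2 of the target; the derived β‑keto ester is used as its equilibrating keto/enol mixture, since its C1 is reset in the vinylation.

**Step 1**
Reactants: 1 (R)‑(+)‑pulegone [(5R)‑5‑methyl‑2‑(propan‑2‑ylidene)cyclohexan‑1‑one]
Product: 3 methyl (5R)‑5‑methyl‑2‑(propan‑2‑ylidene)cyclopentane‑1‑carboxylate (methyl pulegenate; C1 epimers), via pulegone dibromide 2 (not isolated)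
Conditions: Br2, AcOH, 0 °C; then NaOMe, MeOH, reflux
Reagents that add atoms: sodium methoxide, [Na+].[O-]C
Why: Favorskii rearrangement of the dibromo ketone (enolization at C6, cyclopropanone, methoxide opening with loss of the second bromide to restore the isopropylidene group) gives the cyclopentane ester; the methyl‑bearing stereocentre is not involved and stays R.

**Step 2**
Reactants: 3 methyl pulegenate
Product: 4 methyl (1S,5R)‑5‑methyl‑2‑oxocyclopentane‑1‑carboxylate (trans keto form; equilibrating with cis epimer and enol)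
Conditions: O3, CH2Cl2, −78 °C; then Me2S, −78 °C → rt
Reagents that add atoms: ozone, [O-][O+]=O
Why: Ozonolysis with reductive work‑up cleaves the tetrasubstituted exocyclic alkene to the ring ketone and acetone; the configuration at C1 is unimportant because it is reset in step 3.

**Step 3**
Reactants: 4 methyl (1S,5R)‑5‑methyl‑2‑oxocyclopentane‑1‑carboxylate; 5 acetylene
Product: 6 methyl (1R,5R)‑1‑ethenyl‑5‑methyl‑2‑oxocyclopentane‑1‑carboxylate (vinyl trans to the ring methyl)
Conditions: HC≡CH (1 atm), In(OTf)3 (20 mol%), DBU (20 mol%), 3 Å MS, toluene, 100 °C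
Reagents that add atoms: acetylene (5), C#C
Why: In(OTf)3‑catalysed α‑vinylation of a β‑keto ester with acetylene (syn‑carbometalation of the alkyne by the indium enolate, then protonation); the enolate should react on the face anti to the neighbouring C5 methyl, placing the vinyl group trans to it.

**Step 4**
Reactants: 6 methyl (1R,5R)‑1‑ethenyl‑5‑methyl‑2‑oxocyclopentane‑1‑carboxylate; 7 methyl iodoacetate
Product: 8 methyl (1S,5R)‑1‑(1‑iodo‑4‑methoxy‑4‑oxobutyl)‑5‑methyl‑2‑oxocyclopentane‑1‑carboxylate (both epimers at the CHI carbon)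
Conditions: ICH2CO2Me (5 equiv), Et3B (0.2 equiv, in portions), air, CH2Cl2 (1 M), 0 °C → rt
Reagents that add atoms: methyl iodoacetate (7), COC(=O)CI
Why: Iodine‑atom‑transfer radical addition (Kharasch type): the electrophilic •CH2CO2Me radical adds to the terminal vinyl carbon and the adduct radical takes iodine from the excess iodoacetate, which at high iodide concentration and low temperature should outrun its rearrangement; the CHI configuration is irrelevant because this carbon becomes a radical in step 5.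

**Step 5**
Reactants: 8 methyl (1S,5R)‑1‑(1‑iodo‑4‑methoxy‑4‑oxobutyl)‑5‑methyl‑2‑oxocyclopentane‑1‑carboxylate; 9 allyltributylstannane
Product: 12 methyl (1R,2R,6R)‑2‑(3‑methoxy‑3‑oxopropyl)‑6‑methyl‑3‑oxo‑1‑(prop‑2‑en‑1‑yl)cyclohexane‑1‑carboxylate, via secondary alkyl radical 10 (not isolated), via ring‑expanded ester radical 11 (not isolated)
Conditions: allylSnBu3 (3 equiv), AIBN (0.2 equiv, in portions), PhH (0.1 M), 80 °C; aq KF work‑up
Reagents that add atoms: allyltributylstannane (9), C=CC[Sn](CCCC)(CCCC)CCCC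
Why: Proposed new method: Bu3Sn• abstracts iodine from 8 to give the secondary radical 10, which closes 3‑exo‑trig onto the ring ketone carbon and opens the cyclopropyloxy radical by β‑scission of the old C(=O)–C(quaternary) bond (1,2‑acyl shift), so that the arm carbon is inserted and the cyclopentanone becomes the cyclohexanone radical 11; 11 then adds to allyltributylstannane and expels Bu3Sn•, which carries the chain. The closest known reaction types are the Dowd–Beckwith ring expansion of 2‑(haloalkyl) β‑keto esters with Bu3SnH and the Keck allylation of tertiary α‑ester radicals; new is their union, in which the tin hydride is left out and the rearranged radical is intercepted by C–C bond formation at a carbon that becomes quaternary. The six‑membered ring is closed by the 3‑exo‑trig/β‑scission pair (net one‑carbon enlargement of the five‑membered ring), driven by the ester‑stabilised tertiary radical and the release of cyclopentanone strain. C2 of 12 is set in the 3‑exo closure, where the propanoate arm should take the exo position away from the ring and thereby end cis to the C6 methyl (this is also expected to be the equatorial, more stable epimer next to the ketone); C1 is set by allyl transfer to the face of 11 opposite to the two flanking cis substituents, which allylic 1,3‑strain with the planar ester radical should push into pseudo‑axial positions on one face. The step needs rearrangement of 10 to outrun its direct allylation and allylation of 11 to outrun all other fates: the nucleophilic secondary radical 10 is polarity‑mismatched with the electron‑rich stannane, the electrophilic α‑ester radical 11 is matched, and no hydrogen donor is present.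

**Step 6**
Reactants: 12 methyl (1R,2R,6R)‑2‑(3‑methoxy‑3‑oxopropyl)‑6‑methyl‑3‑oxo‑1‑(prop‑2‑en‑1‑yl)cyclohexane‑1‑carboxylate; 13 isopropenylmagnesium bromide
Product: 15 methyl 3‑[(1R,2R,5S,8R)‑2‑methyl‑7‑oxo‑5‑(prop‑1‑en‑2‑yl)‑1‑(prop‑2‑en‑1‑yl)‑6‑oxabicyclo[3.2.1]octan‑8‑yl]propanoate, via tertiary alkoxide 14 (not isolated)
Conditions: CH2=C(CH3)MgBr (1.5 equiv), CeCl3 (1.6 equiv), THF, −78 °C → 0 °C; aq NH4Cl
Reagents that add atoms: isopropenylmagnesium bromide (13), C=C(C)[Mg]Br
Why: Chemoselective organocerium 1,2‑addition to the ketone (esters are left at low temperature); in the chair with the C2 arm and C6 methyl equatorial the C1 ester is axial and blocks the axial trajectory at C3, so the bulky nucleophile should enter equatorially, and the new axial alkoxide, 1,3‑diaxial to that ester, acylates itself to the bridged five‑membered lactone with loss of methoxide, which sets C5 of the bicycle.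

**Step 7**
Reactants: 15 methyl 3‑[(1R,2R,5S,8R)‑2‑methyl‑7‑oxo‑5‑(prop‑1‑en‑2‑yl)‑1‑(prop‑2‑en‑1‑yl)‑6‑oxabicyclo[3.2.1]octan‑8‑yl]propanoate; 16 α‑methylene‑γ‑butyrolactone
Product: 17 methyl 3‑[(1R,2R,5S,8R)‑2‑methyl‑7‑oxo‑1‑[(2E)‑2‑(2‑oxooxolan‑3‑ylidene)ethyl]‑5‑(prop‑1‑en‑2‑yl)‑6‑oxabicyclo[3.2.1]octan‑8‑yl]propanoate
Conditions: 16 (3 equiv), second‑generation Hoveyda–Grubbs catalyst (5 mol%), 2,6‑dichloro‑1,4‑benzoquinone (10 mol%), CH2Cl2, 40 °C
Reagents that add atoms: α‑methylene‑γ‑butyrolactone (16), C=C1CCOC1=O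
Why: Olefin cross‑metathesis of the monosubstituted allyl alkene with the 1,1‑disubstituted acrylate‑type lactone should give the E‑alkylidene lactone with loss of ethylene; the isopropenyl group, a 1,1‑disubstituted alkene on a fully substituted carbon, should stay out of the catalytic cycle, and the quinone suppresses migration of the allyl double bond.

**Step 8**
Reactants: 17 methyl 3‑[(1R,2R,5S,8R)‑2‑methyl‑7‑oxo‑1‑[(2E)‑2‑(2‑oxooxolan‑3‑ylidene)ethyl]‑5‑(prop‑1‑en‑2‑yl)‑6‑oxabicyclo[3.2.1]octan‑8‑yl]propanoate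
Product: 18 methyl 3‑[(1R,2R,5S,8R)‑2‑methyl‑7‑oxo‑1‑[2‑(2‑oxo‑2,5‑dihydrofuran‑3‑yl)ethyl]‑5‑(prop‑1‑en‑2‑yl)‑6‑oxabicyclo[3.2.1]octan‑8‑yl]propanoate (CNP0209666.1)
Conditions: RhCl3·3H2O (10 mol%), MeOH, 60 °C
Reagents that add atoms: none
Why: RhCl3‑catalysed olefin isomerization (Rh–H addition and β‑hydride elimination) should move the exocyclic double bond into the lactone ring to the conjugated endocyclic butenolide; the isopropenyl group has no position to migrate to, methanol cannot scramble the methyl ester, and no stereocentre is touched.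

**Compound list**

1 | (R)‑(+)‑pulegone, (5R)‑5‑methyl‑2‑(propan‑2‑ylidene)cyclohexan‑1‑one | C[C@@H]1CCC(=C(C)C)C(=O)C1 | starting material
2 | pulegone dibromide, (5R)‑2‑bromo‑2‑(2‑bromopropan‑2‑yl)‑5‑methylcyclohexan‑1‑one (C2 epimers) | C[C@@H]1CCC(Br)(C(C)(C)Br)C(=O)C1 | intermediate
3 | methyl (5R)‑5‑methyl‑2‑(propan‑2‑ylidene)cyclopentane‑1‑carboxylate (methyl pulegenate; C1 epimers, trans drawn) | C[C@@H]1CCC(=C(C)C)[C@H]1C(=O)OC | intermediate
4 | methyl (1S,5R)‑5‑methyl‑2‑oxocyclopentane‑1‑carboxylate (trans keto form) | C[C@@H]1CCC(=O)[C@H]1C(=O)OC | intermediate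
5 | acetylene | C#C | starting material
6 | methyl (1R,5R)‑1‑ethenyl‑5‑methyl‑2‑oxocyclopentane‑1‑carboxylate | C[C@@H]1CCC(=O)[C@]1(C=C)C(=O)OC | intermediate
7 | methyl iodoacetate | COC(=O)CI | starting material
8 | methyl (1S,5R)‑1‑(1‑iodo‑4‑methoxy‑4‑oxobutyl)‑5‑methyl‑2‑oxocyclopentane‑1‑carboxylate (CHI epimers) | C[C@@H]1CCC(=O)[C@]1(C(I)CCC(=O)OC)C(=O)OC | intermediate
9 | allyltributylstannane | C=CC[Sn](CCCC)(CCCC)CCCC | starting material
10 | secondary alkyl radical from 8 (radical at the former CHI carbon) | C[C@@H]1CCC(=O)[C@]1([CH]CCC(=O)OC)C(=O)OC | intermediate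
11 | ring‑expanded tertiary α‑ester radical (cyclohexanone, arm cis to methyl) | O=C1CC[C@@H](C)[C](C(=O)OC)[C@H]1CCC(=O)OC | intermediate
12 | methyl (1R,2R,6R)‑2‑(3‑methoxy‑3‑oxopropyl)‑6‑methyl‑3‑oxo‑1‑(prop‑2‑en‑1‑yl)cyclohexane‑1‑carboxylate | O=C1CC[C@@H](C)[C@@](CC=C)(C(=O)OC)[C@H]1CCC(=O)OC | intermediate
13 | isopropenylmagnesium bromide | C=C(C)[Mg]Br | starting material
14 | tertiary alkoxide of methyl (1R,2R,3S,6R)‑3‑hydroxy‑2‑(3‑methoxy‑3‑oxopropyl)‑6‑methyl‑3‑(prop‑1‑en‑2‑yl)‑1‑(prop‑2‑en‑1‑yl)cyclohexane‑1‑carboxylate (SMILES of the alcohol) | C=C(C)[C@]1(O)CC[C@@H](C)[C@@](CC=C)(C(=O)OC)[C@H]1CCC(=O)OC | intermediate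
15 | methyl 3‑[(1R,2R,5S,8R)‑2‑methyl‑7‑oxo‑5‑(prop‑1‑en‑2‑yl)‑1‑(prop‑2‑en‑1‑yl)‑6‑oxabicyclo[3.2.1]octan‑8‑yl]propanoate | C=C(C)[C@@]12CC[C@@H](C)[C@@](CC=C)(C(=O)O1)[C@H]2CCC(=O)OC | intermediate
16 | α‑methylene‑γ‑butyrolactone (3‑methylideneoxolan‑2‑one) | C=C1CCOC1=O | starting material
17 | methyl 3‑[(1R,2R,5S,8R)‑2‑methyl‑7‑oxo‑1‑[(2E)‑2‑(2‑oxooxolan‑3‑ylidene)ethyl]‑5‑(prop‑1‑en‑2‑yl)‑6‑oxabicyclo[3.2.1]octan‑8‑yl]propanoate | C=C(C)[C@@]12CC[C@@H](C)[C@@](C/C=C3\CCOC3=O)(C(=O)O1)[C@H]2CCC(=O)OC | intermediate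
18 | methyl 3‑[(1R,2R,5S,8R)‑2‑methyl‑7‑oxo‑1‑[2‑(2‑oxo‑2,5‑dihydrofuran‑3‑yl)ethyl]‑5‑(prop‑1‑en‑2‑yl)‑6‑oxabicyclo[3.2.1]octan‑8‑yl]propanoate | C=C(C)[C@@]12CC[C@@H](C)[C@@](CCC3=CCOC3=O)(C(=O)O1)[C@H]2CCC(=O)OC | target

**Step count and risks**

Total step count: 8. Longest linear sequence: 8 steps (1 → 18).

Steps most likely to fail:

1. Step 5 (proposed new method). Allyl transfer to the hindered tertiary radical may be too slow, so that chain breakdown or radical disproportionation takes over, or the allyl group may enter on the wrong face of C1. Fallback with known chemistry, setting out from iodide 8 and coming back at ketone 12: the ring expansion is run in its established reductive form (Bu3SnH added slowly, AIBN, PhH, 80 °C) to give methyl (6R)‑2‑(3‑methoxy‑3‑oxopropyl)‑6‑methyl‑3‑oxocyclohexane‑1‑carboxylate F1. Thermodynamic silylation (TMSOTf, Et3N, CH2Cl2) should give the more substituted silyl enol ether, methyl (6R)‑2‑(3‑methoxy‑3‑oxopropyl)‑6‑methyl‑3‑[(trimethylsilyl)oxy]cyclohex‑2‑ene‑1‑carboxylate F2. Saegusa–Ito oxidation (Pd(OAc)2, MeCN, rt) then gives the ene‑keto ester methyl (6R)‑2‑(3‑methoxy‑3‑oxopropyl)‑6‑methyl‑3‑oxocyclohex‑1‑ene‑1‑carboxylate F3. Hosomi–Sakurai addition (allylSiMe3, TiCl4, CH2Cl2, −78 °C) should place the allyl group on C1 trans to the C6 methyl, and DBU equilibration of the ketone α‑carbon C2 to the equatorial epimer returns 12.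

2. Step 6. The nucleophile may add from the axial direction, giving an alcohol that cannot lactonize, or the new alkoxide may be acylated by the side‑chain ester instead of the ring ester. Fallback setting out from ketone 12 and coming back at lactone 15: the addition is worked up at the hydroxy diester stage, including the C3 epimer methyl (1R,2R,3R,6R)‑3‑hydroxy‑2‑(3‑methoxy‑3‑oxopropyl)‑6‑methyl‑3‑(prop‑1‑en‑2‑yl)‑1‑(prop‑2‑en‑1‑yl)cyclohexane‑1‑carboxylate F4. This material is then ionized with a catalytic Brønsted acid (TfOH 5 mol%, CH2Cl2, 0 °C). The tertiary allylic cation at C3 should be captured by the carbonyl oxygen of the syn‑axial C1 ester with loss of methanol; this SN1 lactonization forms the C–O bond from the carboxyl side and is stereoconvergent.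

3. Step 8. The double‑bond migration may stop short or go out of conjugation, and the tertiary allylic lactone C–O bond may ionize under the slightly acidic rhodium conditions. Fallback setting out from lactone 15 and coming back at target 18, building the butenolide without any olefin migration:
   - Lemieux–Johnson cleavage (OsO4 cat., NaIO4, 2,6‑lutidine, dioxane/H2O, 0 °C) of the unhindered monosubstituted alkene should give the aldehyde methyl 3‑[(1R,2R,5S,8R)‑2‑methyl‑7‑oxo‑1‑(2‑oxoethyl)‑5‑(prop‑1‑en‑2‑yl)‑6‑oxabicyclo[3.2.1]octan‑8‑yl]propanoate F5; the isopropenyl group is shielded by its fully substituted, oxygen‑bearing neighbour.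
   - Organocatalytic reductive alkylation of tetronic acid (tetronic acid, Hantzsch ester, L‑proline cat., CH2Cl2, rt) gives the 3‑alkyltetronic acid methyl 3‑[(1R,2R,5S,8R)‑1‑[2‑(4‑hydroxy‑2‑oxo‑2,5‑dihydrofuran‑3‑yl)ethyl]‑2‑methyl‑7‑oxo‑5‑(prop‑1‑en‑2‑yl)‑6‑oxabicyclo[3.2.1]octan‑8‑yl]propanoate F6.
   - Triflation (Tf2O, iPr2NEt, CH2Cl2, −78 °C) gives the enol triflate methyl 3‑[(1R,2R,5S,8R)‑2‑methyl‑7‑oxo‑1‑[2‑(2‑oxo‑4‑{[(trifluoromethyl)sulfonyl]oxy}‑2,5‑dihydrofuran‑3‑yl)ethyl]‑5‑(prop‑1‑en‑2‑yl)‑6‑oxabicyclo[3.2.1]octan‑8‑yl]propanoate F7.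
   - Formate reduction (Pd(OAc)2, PPh3, Bu3N, HCO2H, DMF, 60 °C) removes the triflate and gives 18.

**Further compounds**

F1 | step 5 | methyl (6R)‑2‑(3‑methoxy‑3‑oxopropyl)‑6‑methyl‑3‑oxocyclohexane‑1‑carboxylate (epimers at C1 and C2) | O=C1CC[C@@H](C)C(C(=O)OC)C1CCC(=O)OC
F2 | step 5 | methyl (6R)‑2‑(3‑methoxy‑3‑oxopropyl)‑6‑methyl‑3‑[(trimethylsilyl)oxy]cyclohex‑2‑ene‑1‑carboxylate (C1 epimers) | C[Si](C)(C)OC1=C(CCC(=O)OC)C(C(=O)OC)[C@H](C)CC1
F3 | step 5 | methyl (6R)‑2‑(3‑methoxy‑3‑oxopropyl)‑6‑methyl‑3‑oxocyclohex‑1‑ene‑1‑carboxylate | O=C1CC[C@@H](C)C(C(=O)OC)=C1CCC(=O)OC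
F4 | step 6 | methyl (1R,2R,3R,6R)‑3‑hydroxy‑2‑(3‑methoxy‑3‑oxopropyl)‑6‑methyl‑3‑(prop‑1‑en‑2‑yl)‑1‑(prop‑2‑en‑1‑yl)cyclohexane‑1‑carboxylate | C=C(C)[C@@]1(O)CC[C@@H](C)[C@@](CC=C)(C(=O)OC)[C@H]1CCC(=O)OC
F5 | step 8 | methyl 3‑[(1R,2R,5S,8R)‑2‑methyl‑7‑oxo‑1‑(2‑oxoethyl)‑5‑(prop‑1‑en‑2‑yl)‑6‑oxabicyclo[3.2.1]octan‑8‑yl]propanoate | C=C(C)[C@@]12CC[C@@H](C)[C@@](CC=O)(C(=O)O1)[C@H]2CCC(=O)OC
F6 | step 8 | methyl 3‑[(1R,2R,5S,8R)‑1‑[2‑(4‑hydroxy‑2‑oxo‑2,5‑dihydrofuran‑3‑yl)ethyl]‑2‑methyl‑7‑oxo‑5‑(prop‑1‑en‑2‑yl)‑6‑oxabicyclo[3.2.1]octan‑8‑yl]propanoate | C=C(C)[C@@]12CC[C@@H](C)[C@@](CCC3=C(O)COC3=O)(C(=O)O1)[C@H]2CCC(=O)OC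
F7 | step 8 | methyl 3‑[(1R,2R,5S,8R)‑2‑methyl‑7‑oxo‑1‑[2‑(2‑oxo‑4‑{[(trifluoromethyl)sulfonyl]oxy}‑2,5‑dihydrofuran‑3‑yl)ethyl]‑5‑(prop‑1‑en‑2‑yl)‑6‑oxabicyclo[3.2.1]octan‑8‑yl]propanoate | C=C(C)[C@@]12CC[C@@H](C)[C@@](CCC3=C(OS(=O)(=O)C(F)(F)F)COC3=O)(C(=O)O1)[C@H]2CCC(=O)OC
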